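**Retrosynthetic overview**

1. Core numbering: C1 = CH(aryl), C2 = CH(CH2OH), C3 = C(CHO), C4 = alkene CH, C4a/C8a = fusion carbons of ring A. The strategy rests on the C3(CHO)=C4 enal of ring B, fused to ring A and flanked by the C2–H centre: C3=C4 is an aldol-condensation bond to an aryl aldehyde on C4a, and C3–CHO plus C2–H are what linear hydroformylation of a C2=CH2 group delivers.
2. Target ⇐ bis-MOM ether ⇐ one carbonylative cascade (C3–CHO bond, C3=C4 bond, ring B, C2 centre) from a 2-(diarylmethyl)allyl alcohol whose ring A carries the C4 formyl group.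
3. That alcohol ⇐ acetal cleavage, 1,2-reduction and α-methylenation with formaldehyde ⇐ (S)-3,3-diarylpropanal ⇐ rhodium/chiral diene 1,4-addition of the pendant arylboronic acid to the ring-A enal (sets C1).
4. Ring-A enal ⇐ Suzuki–Miyaura coupling of the bromo acetal from syringaldehyde (MOM ether, bromination, acetal) with a three-carbon alkenylboronate; boronic acid ⇐ 4-bromo-2,6-dimethoxyphenol.
5. Ring order: ring A and the pendant ring are bought as arenes; ring B is the only ring formed, in the key step.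

Key step: step 11

Assumption: the ligand antipodes written in steps 7 and 11 are working assignments from the usual quadrant models; both antipodes of each ligand are accessible, and the one meant is the one that gives (S) at C1 (step 7) and the 1,2-trans product (step 11). The (E)-3,3-diethoxyprop-1-enyl pinacol boronate is taken as a purchasable building block and replaces a Heck coupling of acrolein diethyl acetal, which is less dependable on a di-ortho-substituted, electron-rich bromide.

**Route**

Step 1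
Reactants: 1 syringaldehyde
Product: 2 3,5-dimethoxy-4-(methoxymethoxy)benzaldehyde
Conditions: MOMCl, iPr2NEt, CH2Cl2, 0 °C → rt
Reagents that add atoms: chloromethyl methyl ether, COCCl
Why: O-alkylation of the phenol (Williamson-type MOM ether formation) masks the acidic OH, which would otherwise invite ipso attack in the bromination and quench the later organometallic steps.

Step 2
Reactants: 2 3,5-dimethoxy-4-(methoxymethoxy)benzaldehyde
Product: 3 2-bromo-3,5-dimethoxy-4-(methoxymethoxy)benzaldehyde
Conditions: NBS, DMF, rt, dark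
Reagents that add atoms: N-bromosuccinimide, O=C1CCC(=O)N1Br
Why: Electrophilic aromatic bromination can only occur at the two equivalent free positions, each ortho and para to a methoxy group, and the neutral succinimide by-product leaves the MOM ether alone.

Step 3
Reactants: 3 2-bromo-3,5-dimethoxy-4-(methoxymethoxy)benzaldehyde
Product: 4 2-[2-bromo-3,5-dimethoxy-4-(methoxymethoxy)phenyl]-5,5-dimethyl-1,3-dioxane
Conditions: Me3SiOCH2C(CH3)2CH2OSiMe3, Me3SiOTf (cat.), CH2Cl2, –78 → –20 °C; pyridine quench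
Reagents that add atoms: 2,2-dimethyl-1,3-bis(trimethylsilyloxy)propane, C[Si](C)(C)OCC(C)(C)CO[Si](C)(C)C
Why: Noyori acetalisation, driven by formation of hexamethyldisiloxane, runs under aprotic low-temperature conditions that spare the aryl MOM ether and gives a hydrolysis-resistant 5,5-dimethyl-1,3-dioxane.

Step 4
Reactants: 4 2-[2-bromo-3,5-dimethoxy-4-(methoxymethoxy)phenyl]-5,5-dimethyl-1,3-dioxane; 5 (E)-2-(3,3-diethoxyprop-1-enyl)-4,4,5,5-tetramethyl-1,3,2-dioxaborolane
Product: 7 (E)-3-[6-(5,5-dimethyl-1,3-dioxan-2-yl)-2,4-dimethoxy-3-(methoxymethoxy)phenyl]prop-2-enal, via diethyl acetal 6 (not isolated)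
Conditions: Pd(OAc)2 (3 mol%), SPhos (6 mol%), K3PO4, toluene/H2O, 80 °C; then 5% aq. oxalic acid, THF, 0 °C
Reagents that add atoms: water, O
Why: Suzuki–Miyaura coupling with a bulky dialkylbiarylphosphine handles the di-ortho-substituted electron-rich bromide with retention of the E geometry, and the acyclic allylic diethyl acetal is then hydrolysed far faster than the cyclic aryl acetal (chemoselective acetal hydrolysis).

Step 5
Reactants: 8 4-bromo-2,6-dimethoxyphenol
Product: 9 5-bromo-1,3-dimethoxy-2-(methoxymethoxy)benzene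
Conditions: MOMCl, iPr2NEt, CH2Cl2, 0 °C → rt
Reagents that add atoms: chloromethyl methyl ether, COCCl
Why: MOM ether formation by O-alkylation removes the acidic phenol proton before the bromine–lithium exchange.

Step 6
Reactants: 9 5-bromo-1,3-dimethoxy-2-(methoxymethoxy)benzene
Product: 12 [3,5-dimethoxy-4-(methoxymethoxy)phenyl]boronic acid, via aryllithium 10 (not isolated), via lithium triisopropoxyborate 11 (not isolated)
Conditions: n-BuLi, THF, –78 °C; B(OiPr)3, –78 °C → rt; 1 M HCl to pH 5, 0 °C
Reagents that add atoms: triisopropyl borate, CC(C)OB(OC(C)C)OC(C)C; water, O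
Why: Bromine–lithium exchange followed by borylation and mild hydrolysis is regiospecific at the former C–Br carbon and tolerates the MOM ether.

Step 7
Reactants: 7 (E)-3-[6-(5,5-dimethyl-1,3-dioxan-2-yl)-2,4-dimethoxy-3-(methoxymethoxy)phenyl]prop-2-enal; 12 [3,5-dimethoxy-4-(methoxymethoxy)phenyl]boronic acid
Product: 13 (3S)-3-[6-(5,5-dimethyl-1,3-dioxan-2-yl)-2,4-dimethoxy-3-(methoxymethoxy)phenyl]-3-[3,5-dimethoxy-4-(methoxymethoxy)phenyl]propanal
Conditions: [RhCl(C2H4)2]2 (2.5 mol%), (R,R)-Ph-bod* (5.5 mol%), KOH (0.5 equiv), dioxane/H2O 10:1, 40 °C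
Reagents that add atoms: none
Why: Hayashi–Miyaura 1,4-addition, in which the aryl–rhodium species from transmetallation inserts the enal C=C bond while the C2-symmetric chiral diene exposes one face of the β-carbon, so that C1 is formed as the (S) centre, diene ligands favouring 1,4- over 1,2-addition to the formyl group.

Step 8
Reactants: 13 (3S)-3,3-diarylpropanal; 14 formaldehyde (37% aqueous)
Product: 15 2-{(S)-[6-(5,5-dimethyl-1,3-dioxan-2-yl)-2,4-dimethoxy-3-(methoxymethoxy)phenyl][3,5-dimethoxy-4-(methoxymethoxy)phenyl]methyl}prop-2-enal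
Conditions: pyrrolidine (10 mol%), EtCO2H (10 mol%), i-PrOH, 45 °C
Reagents that add atoms: none
Why: Amine-catalysed α-methylenation (Mannich condensation of the enamine with formaldehyde, then elimination of the amine) installs the C2=CH2 group without touching the non-acidic C1–H, so the C1 configuration is kept.

Step 9
Reactants: 15 2-(diarylmethyl)prop-2-enal
Product: 16 2-{(R)-[6-(5,5-dimethyl-1,3-dioxan-2-yl)-2,4-dimethoxy-3-(methoxymethoxy)phenyl][3,5-dimethoxy-4-(methoxymethoxy)phenyl]methyl}prop-2-en-1-ol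
Conditions: NaBH4, CeCl3·7H2O, MeOH, –20 °C
Reagents that add atoms: none
Why: Luche reduction delivers hydride 1,2 to the enal and leaves the 1,1-disubstituted alkene, the acetal and the MOM ethers unchanged (the descriptor changes from S to R only through the priority rules).

Step 10
Reactants: 16 2-(diarylmethyl)prop-2-en-1-ol with the dioxane acetal
Product: 17 2-{(1R)-1-[3,5-dimethoxy-4-(methoxymethoxy)phenyl]-2-(hydroxymethyl)prop-2-enyl}-3,5-dimethoxy-4-(methoxymethoxy)benzaldehyde
Conditions: 1 M aq. HCl, THF, 0 °C → rt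
Reagents that add atoms: water, O
Why: Acid-catalysed acetal hydrolysis is selective because the aryl-stabilised oxocarbenium ion of the benzaldehyde acetal forms far more readily than the formaldehyde-derived ion of an aryl MOM ether, and the water-rich medium traps it before the alkene can.

Step 11
Reactants: 17 2-(diarylmethyl)allyl alcohol with the C4 formyl group on ring A
Product: 20 (1S,2R)-1-[3,5-dimethoxy-4-(methoxymethoxy)phenyl]-2-(hydroxymethyl)-6,8-dimethoxy-7-(methoxymethoxy)-1,2-dihydronaphthalene-3-carbaldehyde, via hydroxy dialdehyde 18 (not isolated), via aldol adduct 19 (not isolated)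
Conditions: Rh(acac)(CO)2 (2 mol%), (S,R)-DTBM-YanPhos (4 mol%), CO/H2 1:1 (10 bar), Bn2NH (20 mol%), PhCO2H (20 mol%), toluene, 60 °C
Reagents that add atoms: carbon monoxide, [C-]#[O+]
Why: Proposed new method: the rhodium hydride adds across the C2=CH2 bond with the metal on the terminal carbon (a tertiary alkyl at C2 is avoided), CO insertion and hydrogenolysis give γ-hydroxy aldehyde 18 (resting as its five-membered lactol), and its dibenzylamine enamine at C3 attacks the ortho aryl aldehyde C4 to give aldol 19, which loses water to the ring-A-conjugated enal. The closest known reaction types are the enantioselective rhodium-catalysed anti-Markovnikov hydroformylation of 1,1-disubstituted allylic alcohols to β-chiral lactols and amine-mediated domino hydroformylation/aldol condensations; merging them on a substrate that already carries the C1 centre is the untested part. Ring B closes by a 6-(enolexo)-exo-trig aldol addition (C3–C4 bond) followed by E1cB dehydration. The C2 centre arises when hydride is delivered to C2 during alkene insertion, and its configuration is fixed by the chiral phosphine–phosphoramidite ligand (antipode chosen to be matched with C1 for the 1,2-trans product), because the two aryl groups on C1 are too similar for substrate control. The step needs linear regioselectivity, secured by the 1,1-disubstituted alkene, and a single aldol direction, secured because the aryl aldehyde cannot enolise and the C3 aldehyde is the only enamine donor. The enal formed is trisubstituted and conjugated and so should not be hydroformylated further, and C2 cannot epimerise through the enal because its C–H bond is cross-conjugated.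

Step 12
Reactants: 20 bis-MOM ether of the target
Product: 21 (1S,2R)-7-hydroxy-1-(4-hydroxy-3,5-dimethoxyphenyl)-2-(hydroxymethyl)-6,8-dimethoxy-1,2-dihydronaphthalene-3-carbaldehyde
Conditions: 3 M aq. HCl, THF, 40 °C
Reagents that add atoms: none
Why: Acid-catalysed hydrolysis of the two aryl methoxymethyl ethers (acetal cleavage) frees both phenols, and neither stereocentre is acidified by the enal under these conditions, so the (1S,2R) configuration is retained.

**Compound list**

1 | syringaldehyde | COc1cc(C=O)cc(OC)c1O | starting material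
2 | 3,5-dimethoxy-4-(methoxymethoxy)benzaldehyde | COCOc1c(OC)cc(C=O)cc1OC | intermediate
3 | 2-bromo-3,5-dimethoxy-4-(methoxymethoxy)benzaldehyde | COCOc1c(OC)cc(C=O)c(Br)c1OC | intermediate
4 | 2-[2-bromo-3,5-dimethoxy-4-(methoxymethoxy)phenyl]-5,5-dimethyl-1,3-dioxane | COCOc1c(OC)cc(C2OCC(C)(C)CO2)c(Br)c1OC | intermediate
5 | (E)-2-(3,3-diethoxyprop-1-enyl)-4,4,5,5-tetramethyl-1,3,2-dioxaborolane | CCOC(OCC)/C=C/B1OC(C)(C)C(C)(C)O1 | starting material
6 | 2-{2-[(E)-3,3-diethoxyprop-1-enyl]-3,5-dimethoxy-4-(methoxymethoxy)phenyl}-5,5-dimethyl-1,3-dioxane | COCOc1c(OC)cc(C2OCC(C)(C)CO2)c(/C=C/C(OCC)OCC)c1OC | intermediate (not isolated)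
7 | (E)-3-[6-(5,5-dimethyl-1,3-dioxan-2-yl)-2,4-dimethoxy-3-(methoxymethoxy)phenyl]prop-2-enal | COCOc1c(OC)cc(C2OCC(C)(C)CO2)c(/C=C/C=O)c1OC | intermediate
8 | 4-bromo-2,6-dimethoxyphenol | COc1cc(Br)cc(OC)c1O | starting material
9 | 5-bromo-1,3-dimethoxy-2-(methoxymethoxy)benzene | COCOc1c(OC)cc(Br)cc1OC | intermediate
10 | [3,5-dimethoxy-4-(methoxymethoxy)phenyl]lithium | COCOc1c(OC)cc([Li])cc1OC | intermediate (not isolated)
11 | lithium [3,5-dimethoxy-4-(methoxymethoxy)phenyl]tri(propan-2-yloxy)borate | COCOc1c(OC)cc([B-](OC(C)C)(OC(C)C)OC(C)C)cc1OC.[Li+] | intermediate (not isolated)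
12 | [3,5-dimethoxy-4-(methoxymethoxy)phenyl]boronic acid | COCOc1c(OC)cc(B(O)O)cc1OC | intermediate
13 | (3S)-3-[6-(5,5-dimethyl-1,3-dioxan-2-yl)-2,4-dimethoxy-3-(methoxymethoxy)phenyl]-3-[3,5-dimethoxy-4-(methoxymethoxy)phenyl]propanal | COc1cc([C@H](CC=O)c2c(C3OCC(C)(C)CO3)cc(OC)c(OCOC)c2OC)cc(OC)c1OCOC | intermediate
14 | formaldehyde | C=O | starting material
15 | 2-{(S)-[6-(5,5-dimethyl-1,3-dioxan-2-yl)-2,4-dimethoxy-3-(methoxymethoxy)phenyl][3,5-dimethoxy-4-(methoxymethoxy)phenyl]methyl}prop-2-enal | COc1cc([C@H](C(=C)C=O)c2c(C3OCC(C)(C)CO3)cc(OC)c(OCOC)c2OC)cc(OC)c1OCOC | intermediate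
16 | 2-{(R)-[6-(5,5-dimethyl-1,3-dioxan-2-yl)-2,4-dimethoxy-3-(methoxymethoxy)phenyl][3,5-dimethoxy-4-(methoxymethoxy)phenyl]methyl}prop-2-en-1-ol | COc1cc([C@H](C(=C)CO)c2c(C3OCC(C)(C)CO3)cc(OC)c(OCOC)c2OC)cc(OC)c1OCOC | intermediate
17 | 2-{(1R)-1-[3,5-dimethoxy-4-(methoxymethoxy)phenyl]-2-(hydroxymethyl)prop-2-enyl}-3,5-dimethoxy-4-(methoxymethoxy)benzaldehyde | COc1cc([C@H](C(=C)CO)c2c(C=O)cc(OC)c(OCOC)c2OC)cc(OC)c1OCOC | intermediate (key-step precursor)
18 | 2-{(1S,2S)-1-[3,5-dimethoxy-4-(methoxymethoxy)phenyl]-2-(hydroxymethyl)-4-oxobutyl}-3,5-dimethoxy-4-(methoxymethoxy)benzaldehyde (in equilibrium with its five-membered lactol) | COc1cc([C@H]([C@@H](CO)CC=O)c2c(C=O)cc(OC)c(OCOC)c2OC)cc(OC)c1OCOC | intermediate (not isolated)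
19 | (1S,2R)-4-hydroxy-1-[3,5-dimethoxy-4-(methoxymethoxy)phenyl]-2-(hydroxymethyl)-6,8-dimethoxy-7-(methoxymethoxy)-1,2,3,4-tetrahydronaphthalene-3-carbaldehyde (C3 and C4 unassigned) | COc1cc([C@H]2c3c(cc(OC)c(OCOC)c3OC)C(O)C(C=O)[C@@H]2CO)cc(OC)c1OCOC | intermediate (not isolated)
20 | (1S,2R)-1-[3,5-dimethoxy-4-(methoxymethoxy)phenyl]-2-(hydroxymethyl)-6,8-dimethoxy-7-(methoxymethoxy)-1,2-dihydronaphthalene-3-carbaldehyde | COc1cc([C@H]2c3c(cc(OC)c(OCOC)c3OC)C=C(C=O)[C@@H]2CO)cc(OC)c1OCOC | intermediate (key-step product)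
21 | (1S,2R)-7-hydroxy-1-(4-hydroxy-3,5-dimethoxyphenyl)-2-(hydroxymethyl)-6,8-dimethoxy-1,2-dihydronaphthalene-3-carbaldehyde (1,2-trans) | COc1cc([C@H]2c3c(cc(OC)c(O)c3OC)C=C(C=O)[C@@H]2CO)cc(OC)c1O | target

**Count**

Total steps: 12. Longest linear sequence: 10 steps (steps 1–4 and 7–12); steps 5–6 make the boronic acid branch.

**Steps most likely to fail**

1. Step 11 (the proposed new method).
   - What may go wrong: hydride delivery to the wrong face of C2 if ligand and C1 centre are mismatched, giving cis/trans mixtures that cannot be corrected after ring closure; slow insertion at the hindered alkene with competing alkene hydrogenation or isomerisation; reduction of the enamine (hydroaminomethylation) instead of aldol closure.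
   - Fallback with known chemistry, from 13 back to 20: Pinnick oxidation of 13 (NaClO2, NaH2PO4, 2-methyl-2-butene, t-BuOH/H2O) should give the (3S)-3,3-diarylpropanoic acid F1. Activation as the mixed pivalic anhydride (PivCl, Et3N) and acylation of lithiated (S)-4-benzyl-2-oxazolidinone should give the N-acyl oxazolidinone F2. Evans alkylation (NaN(SiMe3)2, THF, –78 °C; allyl iodide) should give the α-allyl imide F3; here the auxiliary, not the C1 centre, sets C2, the electrophile entering anti to the benzyl group of the chelated Z-enolate. LiBH4 (THF, 0 °C) cleaves the auxiliary to the 2-(diarylmethyl)pent-4-en-1-ol F4. Lemieux–Johnson cleavage (OsO4 cat., NaIO4, 2,6-lutidine, dioxane/H2O) gives the acetal-protected γ-hydroxy aldehyde F5, resting as its lactol. The conditions of step 10 convert F5 into 18, and Bn2NH·CF3CO2H in toluene at 50 °C effects the same 6-(enolexo)-exo-trig aldol condensation to 20, where the route is rejoined.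

2. Step 7.
   - What may go wrong: slow insertion at the β-carbon that bears the di-ortho-substituted ring A, so that protodeboronation of 12 and 1,2-addition to the formyl group take over; or weak facial discrimination by the diene.
   - Fallback, from 7 back to 13: Pinnick oxidation of 7 gives the (E)-cinnamic acid F6, which is converted through its pivalic mixed anhydride into the N-enoyl (R)-4-phenyl-2-oxazolidinone F7. The arylmagnesium bromide F8 is made from bromide 9 and Mg in THF. Its CuBr·SMe2-mediated conjugate addition to F7 (THF, –40 → 0 °C) should give the β,β-diaryl imide F9, the aryl group entering anti to the phenyl group of the magnesium-chelated s-cis imide. LiBH4 gives the (3S)-3,3-diarylpropan-1-ol F10, and Dess–Martin oxidation returns 13.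

3. Step 4.
   - What may go wrong: partial loss of the cyclic acetal during the acidic unmasking of 6, which would expose a second formyl group, or protodeboronation of the alkenylboronate before coupling.
   - Fallback, from 4 back to 7: bromine–lithium exchange on 4 (n-BuLi, THF, –78 °C) and quenching with DMF gives the benzaldehyde F11. Wittig olefination with Ph3P=CHCHO (toluene, 90 °C) gives the E enal 7 without any acid treatment.

**Further compounds**

F1 | step 11 | (3S)-3-[6-(5,5-dimethyl-1,3-dioxan-2-yl)-2,4-dimethoxy-3-(methoxymethoxy)phenyl]-3-[3,5-dimethoxy-4-(methoxymethoxy)phenyl]propanoic acid | COc1cc([C@H](CC(=O)O)c2c(C3OCC(C)(C)CO3)cc(OC)c(OCOC)c2OC)cc(OC)c1OCOC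
F2 | step 11 | (4S)-4-benzyl-3-{(3S)-3-[6-(5,5-dimethyl-1,3-dioxan-2-yl)-2,4-dimethoxy-3-(methoxymethoxy)phenyl]-3-[3,5-dimethoxy-4-(methoxymethoxy)phenyl]propanoyl}-1,3-oxazolidin-2-one | COc1cc([C@H](CC(=O)N4[C@@H](Cc5ccccc5)COC4=O)c2c(C3OCC(C)(C)CO3)cc(OC)c(OCOC)c2OC)cc(OC)c1OCOC
F3 | step 11 | (4S)-4-benzyl-3-{(2S)-2-[(S)-diarylmethyl]pent-4-enoyl}-1,3-oxazolidin-2-one (aryl groups as in 13; C1 S, C2 S) | COc1cc([C@H]([C@H](CC=C)C(=O)N4[C@@H](Cc5ccccc5)COC4=O)c2c(C3OCC(C)(C)CO3)cc(OC)c(OCOC)c2OC)cc(OC)c1OCOC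
F4 | step 11 | (2S)-2-[(S)-diarylmethyl]pent-4-en-1-ol (aryl groups as in 13) | COc1cc([C@H]([C@@H](CO)CC=C)c2c(C3OCC(C)(C)CO3)cc(OC)c(OCOC)c2OC)cc(OC)c1OCOC
F5 | step 11 | (3S)-3-[(S)-diarylmethyl]-4-hydroxybutanal (aryl groups as in 13; resting as its lactol) | COc1cc([C@H]([C@@H](CO)CC=O)c2c(C3OCC(C)(C)CO3)cc(OC)c(OCOC)c2OC)cc(OC)c1OCOC
F6 | step 7 | (E)-3-[6-(5,5-dimethyl-1,3-dioxan-2-yl)-2,4-dimethoxy-3-(methoxymethoxy)phenyl]prop-2-enoic acid | COCOc1c(OC)cc(C2OCC(C)(C)CO2)c(/C=C/C(=O)O)c1OC
F7 | step 7 | (4R)-3-{(E)-3-[6-(5,5-dimethyl-1,3-dioxan-2-yl)-2,4-dimethoxy-3-(methoxymethoxy)phenyl]prop-2-enoyl}-4-phenyl-1,3-oxazolidin-2-one | COCOc1c(OC)cc(C2OCC(C)(C)CO2)c(/C=C/C(=O)N3[C@H](c4ccccc4)COC3=O)c1OC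
F8 | step 7 | [3,5-dimethoxy-4-(methoxymethoxy)phenyl]magnesium bromide | COCOc1c(OC)cc([Mg]Br)cc1OC
F9 | step 7 | (4R)-3-{(3S)-3-[6-(5,5-dimethyl-1,3-dioxan-2-yl)-2,4-dimethoxy-3-(methoxymethoxy)phenyl]-3-[3,5-dimethoxy-4-(methoxymethoxy)phenyl]propanoyl}-4-phenyl-1,3-oxazolidin-2-one | COc1cc([C@H](CC(=O)N4[C@H](c5ccccc5)COC4=O)c2c(C3OCC(C)(C)CO3)cc(OC)c(OCOC)c2OC)cc(OC)c1OCOC
F10 | step 7 | (3S)-3-[6-(5,5-dimethyl-1,3-dioxan-2-yl)-2,4-dimethoxy-3-(methoxymethoxy)phenyl]-3-[3,5-dimethoxy-4-(methoxymethoxy)phenyl]propan-1-ol | COc1cc([C@H](CCO)c2c(C3OCC(C)(C)CO3)cc(OC)c(OCOC)c2OC)cc(OC)c1OCOC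
F11 | step 4 | 6-(5,5-dimethyl-1,3-dioxan-2-yl)-2,4-dimethoxy-3-(methoxymethoxy)benzaldehyde | COCOc1c(OC)cc(C2OCC(C)(C)CO2)c(C=O)c1OC
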